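**Plan**

Numbering (drimane): ring A = C1–C5 and C10, ring B = C5–C10, C11 = CH2O, C12 = exocyclic CH2. Retrosynthesis: cut the C11–O aryl ether, put a temporary carbonyl on C1, then cut C2–C3 (aldol) and C5–C10 (allylic alkylation) together, which opens both rings to a monocyclic δ-lactone; the lactone is cut at its ester C–O bond, at C6–C7 (alkenyl addition), at C8=C12 (methylenation) and at C9–C10 (conjugate addition).
Enabling feature: C5 is the far end of the ring B pentadienyl array C5–C6=C7–C8=C12, C10 is quaternary and α to C1, and the neopentyl carbinol C3 is 1,3 to C1; with a C1 carbonyl, C10 and C2 become the two nucleophilic ends of a three-carbon unit that meet a π-pentadienyl palladium terminus (C5) and a non-enolisable aldehyde (C3).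
Forward: an acyclic chain is assembled and tied into a temporary β-keto δ-lactone; one operation then extrudes CO2, closes ring B at C5–C10 with the diene already in place and closes ring A at C2–C3; the C1 oxygen is removed and the coumarin is attached last.
Stereochemistry: C9 is set by amine catalysis; C10 and C5 are relayed from it in the ring B closure and C3 in the aldol closure; the C7 and C10 centres of the lactone are trigonal in the key intermediate and need no control.

Key step: step 9

Remark: compounds 1, 2, 4, 8 and 19 are taken as commercial; centres that are erased in step 9 are carried as epimer mixtures and are left open in the SMILES.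

Step 1
Reactants: 1 tert-butyl(dimethyl)(prop-2-en-1-yloxy)silane; 2 (2E)-but-2-enal
Product: 3 (2E)-4-{[tert-butyl(dimethyl)silyl]oxy}but-2-enal
Conditions: second-generation Hoveyda–Grubbs catalyst (2 mol%), 2 (4 equiv), CH2Cl2, 40 °C
Reagents that add atoms: none
Why: Olefin cross-metathesis of the terminal allyl ether with excess crotonaldehyde should give the E-enal under thermodynamic control while propene escapes.

Step 2
Reactants: 4 methyl 3-hydroxy-2,2-dimethylpropanoate
Product: 5 methyl 2,2-dimethyl-3-oxopropanoate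
Conditions: Dess–Martin periodinane, CH2Cl2, 0 → 23 °C
Reagents that add atoms: none
Why: Dess–Martin oxidation of a primary neopentyl alcohol should stop cleanly at the non-enolisable aldehyde.

Step 3
Reactants: 5 methyl 2,2-dimethyl-3-oxopropanoate
Product: 6 methyl (3E)-4-iodo-2,2-dimethylbut-3-enoate
Conditions: CHI3, CrCl2, THF, 0 → 23 °C
Reagents that add atoms: iodoform, IC(I)I
Why: Takai iodo-olefination through a geminal dichromium species should give the E-vinyl iodide, the hindered ester being inert to CrCl2.

Step 4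
Reactants: 6 methyl (3E)-4-iodo-2,2-dimethylbut-3-enoate
Product: 7 (3E)-4-iodo-2,2-dimethylbut-3-en-1-ol
Conditions: i-Bu2AlH, CH2Cl2, −78 → 0 °C
Reagents that add atoms: none
Why: Hydride reduction of the ester with i-Bu2AlH should give the primary alcohol and leave the vinyl iodide untouched.

Step 5
Reactants: 8 methyl 2-methyl-3-oxobutanoate; 3 (2E)-4-{[tert-butyl(dimethyl)silyl]oxy}but-2-enal
Product: 9 methyl (3R)-2-acetyl-3-({[tert-butyl(dimethyl)silyl]oxy}methyl)-2-methyl-5-oxopentanoate (both C-2 epimers)
Conditions: (S)-2-[diphenyl(trimethylsilyloxy)methyl]pyrrolidine (10 mol%), PhCO2H (10 mol%), EtOH, 0 → 23 °C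
Reagents that add atoms: none
Why: Iminium-ion Michael addition: the diarylmethyl silyl ether group of the S catalyst shields one face of the E-iminium ion, so the β-keto ester should add to the open face of the β-carbon and set C9 as R, the quaternary C-2 centre being of no consequence.

Step 6
Reactants: 9 methyl (3R)-2-acetyl-3-({[tert-butyl(dimethyl)silyl]oxy}methyl)-2-methyl-5-oxopentanoate
Product: 10 methyl (3R)-2-acetyl-3-({[tert-butyl(dimethyl)silyl]oxy}methyl)-4-formyl-2-methylpent-4-enoate (both C-2 epimers)
Conditions: aqueous CH2O, pyrrolidine (10 mol%), EtCO2H (10 mol%), i-PrOH, 45 °C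
Reagents that add atoms: formaldehyde, C=O
Why: Amine-catalysed Mannich condensation with formaldehyde (α-methylenation of an aldehyde) should install the future C12 methylene, and C9 is kept because it is not α to the carbonyl.

Step 7
Reactants: 10 methyl (3R)-2-acetyl-3-({[tert-butyl(dimethyl)silyl]oxy}methyl)-4-formyl-2-methylpent-4-enoate; 7 (3E)-4-iodo-2,2-dimethylbut-3-en-1-ol
Product: 12 (4R)-3-acetyl-4-({[tert-butyl(dimethyl)silyl]oxy}methyl)-6-[(1E)-4-hydroxy-3,3-dimethylbut-1-en-1-yl]-3-methyl-5-methylideneoxan-2-one as a mixture of epimers at C-3 and C-6, via hydroxy ester 11 (not isolated)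
Conditions: CrCl2, NiCl2 (2 mol%), DMSO, 23 °C; aqueous work-up; then Bu2SnO (10 mol%), toluene, 80 °C
Reagents that add atoms: none
Why: The Nozaki–Hiyama–Kishi reaction should add the alkenylchromium species, formed with retention of the E geometry, to the aldehyde only (ketone, ester and free hydroxyl are tolerated), and tin-catalysed transesterification then closes the six-membered lactone through the new secondary alcohol; the new carbinol centre needs no control because it is ionised in step 9.

Step 8
Reactants: 12 (4R)-3-acetyl-4-({[tert-butyl(dimethyl)silyl]oxy}methyl)-6-[(1E)-4-hydroxy-3,3-dimethylbut-1-en-1-yl]-3-methyl-5-methylideneoxan-2-one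
Product: 13 (3E)-4-[(4R)-5-acetyl-4-({[tert-butyl(dimethyl)silyl]oxy}methyl)-5-methyl-3-methylidene-6-oxooxan-2-yl]-2,2-dimethylbut-3-enal
Conditions: Dess–Martin periodinane, CH2Cl2, 23 °C
Reagents that add atoms: none
Why: Dess–Martin oxidation of the only free hydroxyl should give the non-enolisable C3 aldehyde without touching the lactone or the silyl ether.

Step 9
Reactants: 13 (3E)-4-[(4R)-5-acetyl-4-({[tert-butyl(dimethyl)silyl]oxy}methyl)-5-methyl-3-methylidene-6-oxooxan-2-yl]-2,2-dimethylbut-3-enal
Product: 15 (3R,4aR,8R,8aR)-8-({[tert-butyl(dimethyl)silyl]oxy}methyl)-3-hydroxy-4,4,8a-trimethyl-7-methylidene-3,4,4a,7,8,8a-hexahydronaphthalen-1(2H)-one, via monocyclic keto aldehyde 14 (not isolated)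
Conditions: Pd2(dba)3 (2.5 mol%), PPh3 (12 mol%), DBU (0.3 equiv), THF (0.01 M), 23 → 40 °C
Reagents that add atoms: none
Why: Proposed new method: zerovalent palladium should ionise the doubly allylic lactone C7–O bond of 13 to a π-pentadienyl palladium carboxylate, the β-keto carboxylate then loses CO2 to give the regiodefined tetrasubstituted C1=C10 enolate, and this carbon nucleophile can reach only the C5 terminus of the pentadienyl unit, which closes ring B and leaves the C6=C7–C8=CH2 diene in its final place; DBU then enolises the new methyl ketone, which can enolise only towards C2, and C2 adds to the C3 aldehyde to close ring A. The closest known reaction types are the Tsuji decarboxylative allylation of allyl β-keto esters and the oxygen-to-carbon allyl shift of allyl vinyl ethers under zerovalent palladium, combined with a base-mediated intramolecular aldol addition. Ring B closes in a chair-like 6-endo mode on the pentadienyl system (closure at C7 or C12 would give a cyclobutane) and ring A in a 6-enolendo-exo-trig aldol mode. C10 is controlled by allylic 1,3-strain in the enolate (H-9 eclipses the enolate double bond, so C5 bonds anti to the C9 silyloxymethyl group and the methyl group becomes axial), C5 by the syn position of the bulky CMe2CHO group on the allyl terminus (equatorial in the chair, hence cis to the C10 methyl) and C3 by reversible aldol addition that should favour the equatorial alcohol of the trans-decalin. The step needs carbon over oxygen allylation, secured because the cyclic enol ethers from oxygen attack re-ionise under the catalyst, and it needs no control at C7 or C10 of 13, since both centres are trigonal in the ion pair; β-hydride loss from the palladium intermediate is blocked because C4 and C8 carry no hydrogen.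

Step 10
Reactants: 15 (3R,4aR,8R,8aR)-8-({[tert-butyl(dimethyl)silyl]oxy}methyl)-3-hydroxy-4,4,8a-trimethyl-7-methylidene-3,4,4a,7,8,8a-hexahydronaphthalen-1(2H)-one
Product: 16 4-methylbenzenesulfonohydrazone (C-1 tosylhydrazone) of 15
Conditions: TsNHNH2, EtOH, 60 °C
Reagents that add atoms: 4-methylbenzenesulfonohydrazide, Cc1ccc(cc1)S(=O)(=O)NN
Why: Hydrazone formation at the only carbonyl group should proceed without change at the stereocentres.

Step 11
Reactants: 16 4-methylbenzenesulfonohydrazone of 15
Product: 17 (2R,4aR,5R,8aS)-5-({[tert-butyl(dimethyl)silyl]oxy}methyl)-1,1,4a-trimethyl-6-methylidene-1,2,3,4,4a,5,6,8a-octahydronaphthalen-2-ol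
Conditions: catecholborane, CHCl3, 0 °C; then NaOAc·3H2O, 60 °C
Reagents that add atoms: none
Why: Hydride reduction of the tosylhydrazone followed by loss of sulfinate and N2 (reductive deoxygenation of a ketone by way of its tosylhydrazone) should turn C1 into CH2 under conditions that leave the diene and the C3 carbinol alone.

Step 12
Reactants: 17 (2R,4aR,5R,8aS)-5-({[tert-butyl(dimethyl)silyl]oxy}methyl)-1,1,4a-trimethyl-6-methylidene-1,2,3,4,4a,5,6,8a-octahydronaphthalen-2-ol
Product: 18 (2R,4aR,5R,8aS)-5-(hydroxymethyl)-1,1,4a-trimethyl-6-methylidene-1,2,3,4,4a,5,6,8a-octahydronaphthalen-2-ol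
Conditions: Bu4NF, THF, 23 °C
Reagents that add atoms: none
Why: Fluoride cleavage of the primary silyl ether should free the C11 hydroxyl.

Step 13
Reactants: 18 (2R,4aR,5R,8aS)-5-(hydroxymethyl)-1,1,4a-trimethyl-6-methylidene-1,2,3,4,4a,5,6,8a-octahydronaphthalen-2-ol; 19 7-hydroxy-2H-chromen-2-one
Product: 20 7-{[(1R,4aS,6R,8aR)-6-hydroxy-5,5,8a-trimethyl-2-methylidene-1,2,4a,5,6,7,8,8a-octahydronaphthalen-1-yl]methoxy}-2H-chromen-2-one
Conditions: PPh3, diisopropyl azodicarboxylate, THF, 0 → 23 °C
Reagents that add atoms: none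
Why: Mitsunobu etherification with the acidic phenol should take place at the primary C11 hydroxyl only, because the C3 hydroxyl is flanked by the quaternary C4, and no stereocentre is involved.

**Compound list**

1 | tert-butyl(dimethyl)(prop-2-en-1-yloxy)silane | C=CCO[Si](C)(C)C(C)(C)C | starting material
2 | (2E)-but-2-enal | C/C=C/C=O | starting material
3 | (2E)-4-{[tert-butyl(dimethyl)silyl]oxy}but-2-enal | O=C/C=C/CO[Si](C)(C)C(C)(C)C | intermediate
4 | methyl 3-hydroxy-2,2-dimethylpropanoate | COC(=O)C(C)(C)CO | starting material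
5 | methyl 2,2-dimethyl-3-oxopropanoate | COC(=O)C(C)(C)C=O | intermediate
6 | methyl (3E)-4-iodo-2,2-dimethylbut-3-enoate | COC(=O)C(C)(C)/C=C/I | intermediate
7 | (3E)-4-iodo-2,2-dimethylbut-3-en-1-ol | OCC(C)(C)/C=C/I | intermediate
8 | methyl 2-methyl-3-oxobutanoate (racemic) | COC(=O)C(C)C(C)=O | starting material
9 | methyl (3R)-2-acetyl-3-({[tert-butyl(dimethyl)silyl]oxy}methyl)-2-methyl-5-oxopentanoate (both C-2 epimers) | O=CC[C@@H](CO[Si](C)(C)C(C)(C)C)C(C)(C(C)=O)C(=O)OC | intermediate
10 | methyl (3R)-2-acetyl-3-({[tert-butyl(dimethyl)silyl]oxy}methyl)-4-formyl-2-methylpent-4-enoate (both C-2 epimers) | O=CC(=C)[C@@H](CO[Si](C)(C)C(C)(C)C)C(C)(C(C)=O)C(=O)OC | intermediate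
11 | methyl (3R,6E)-2-acetyl-3-({[tert-butyl(dimethyl)silyl]oxy}methyl)-5,9-dihydroxy-2,8,8-trimethyl-4-methylidenenon-6-enoate (epimers at C-2 and C-5) | OCC(C)(C)/C=C/C(O)C(=C)[C@@H](CO[Si](C)(C)C(C)(C)C)C(C)(C(C)=O)C(=O)OC | intermediate
12 | (4R)-3-acetyl-4-({[tert-butyl(dimethyl)silyl]oxy}methyl)-6-[(1E)-4-hydroxy-3,3-dimethylbut-1-en-1-yl]-3-methyl-5-methylideneoxan-2-one (epimers at C-3 and C-6) | O=C1OC(/C=C/C(C)(C)CO)C(=C)[C@@H](CO[Si](C)(C)C(C)(C)C)C1(C)C(C)=O | intermediate
13 | (3E)-4-[(4R)-5-acetyl-4-({[tert-butyl(dimethyl)silyl]oxy}methyl)-5-methyl-3-methylidene-6-oxooxan-2-yl]-2,2-dimethylbut-3-enal (epimers at oxane C-2 and C-5) | O=C1OC(/C=C/C(C)(C)C=O)C(=C)[C@@H](CO[Si](C)(C)C(C)(C)C)C1(C)C(C)=O | intermediate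
14 | 2-[(1R,5R,6R)-6-acetyl-5-({[tert-butyl(dimethyl)silyl]oxy}methyl)-6-methyl-4-methylidenecyclohex-2-en-1-yl]-2-methylpropanal | C=C1C=C[C@H](C(C)(C)C=O)[C@@](C)(C(C)=O)[C@@H]1CO[Si](C)(C)C(C)(C)C | intermediate
15 | (3R,4aR,8R,8aR)-8-({[tert-butyl(dimethyl)silyl]oxy}methyl)-3-hydroxy-4,4,8a-trimethyl-7-methylidene-3,4,4a,7,8,8a-hexahydronaphthalen-1(2H)-one | C=C1C=C[C@@H]2C(C)(C)[C@H](O)CC(=O)[C@@]2(C)[C@@H]1CO[Si](C)(C)C(C)(C)C | intermediate
16 | 4-methylbenzenesulfonohydrazone (C-1 tosylhydrazone) of 15 | C=C1C=C[C@@H]2C(C)(C)[C@H](O)CC(=NNS(=O)(=O)c3ccc(C)cc3)[C@@]2(C)[C@@H]1CO[Si](C)(C)C(C)(C)C | intermediate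
17 | (2R,4aR,5R,8aS)-5-({[tert-butyl(dimethyl)silyl]oxy}methyl)-1,1,4a-trimethyl-6-methylidene-1,2,3,4,4a,5,6,8a-octahydronaphthalen-2-ol | C=C1C=C[C@@H]2C(C)(C)[C@H](O)CC[C@@]2(C)[C@@H]1CO[Si](C)(C)C(C)(C)C | intermediate
18 | (2R,4aR,5R,8aS)-5-(hydroxymethyl)-1,1,4a-trimethyl-6-methylidene-1,2,3,4,4a,5,6,8a-octahydronaphthalen-2-ol | C=C1C=C[C@@H]2C(C)(C)[C@H](O)CC[C@@]2(C)[C@@H]1CO | intermediate
19 | 7-hydroxy-2H-chromen-2-one (umbelliferone) | O=c1ccc2ccc(O)cc2o1 | starting material
20 | 7-{[(1R,4aS,6R,8aR)-6-hydroxy-5,5,8a-trimethyl-2-methylidene-1,2,4a,5,6,7,8,8a-octahydronaphthalen-1-yl]methoxy}-2H-chromen-2-one | C=C1C=C[C@@H]2C(C)(C)[C@H](O)CC[C@@]2(C)[C@@H]1COc1ccc2ccc(=O)oc2c1 | target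

Total steps: 13. Longest linear sequence: 10 steps (steps 1 and 5–13; the branch through steps 2–4 and 7–13 is equally long).

**Steps most likely to fail**

Step 9. The tetrasubstituted enolate may be quenched by proton transfer, or loss of CO2 from the palladium carboxylate may lag behind return of the ion pair to the lactone, so that no bond to C5 is formed. The fallback sets out from 13 and comes back at 15, and it stores the enolate as an enol ether instead of unveiling it by decarboxylation. Saponification of the lactone with LiOH in aqueous THF, mild acidification and gentle warming should decarboxylate the β-keto acid to the δ-hydroxy ketone (3E,7S)-7-({[tert-butyl(dimethyl)silyl]oxy}methyl)-5-hydroxy-2,2,8-trimethyl-6-methylidene-9-oxodec-3-enal F1. Acid-catalysed cyclodehydration (pyridinium p-toluenesulfonate, 4 Å sieves, benzene) should then give the cyclic enol ether (3E)-4-[4-({[tert-butyl(dimethyl)silyl]oxy}methyl)-5,6-dimethyl-3-methylidene-3,4-dihydro-2H-pyran-2-yl]-2,2-dimethylbut-3-enal F2, an allyl vinyl ether with the C9 configuration of 13. The known oxygen-to-carbon allyl shift of allyl vinyl ethers under zerovalent palladium (Pd(PPh3)4, DMSO, 60 °C), followed by DBU, should deliver 15 by way of 14 through the same ion pair and the same stereochemical arguments.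

Step 10. Condensation at the hindered C1 carbonyl may be slow, so that β-elimination of the C3 hydroxyl or retro-aldol opening of ring A takes over. The fallback sets out from 15 and comes back at 18, bypassing steps 11 and 12, and removes the oxygen by a radical route. Silylation (t-BuMe2SiOTf, 2,6-lutidine) should give the C3 silyl ether of 15 F3, and NaBH4 reduction the C1 alcohol F4 (either epimer serves). Treatment with NaH, CS2 and MeI should give the S-methyl xanthate F5, and Barton–McCombie deoxygenation (Bu3SnH, azobisisobutyronitrile, toluene, 90 °C) the bis-silyl ether of 18 F6. Bu4NF in THF at 50 °C should then remove both silyl groups and return 18.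

Step 13. Displacement at the β-branched C11 alkoxyphosphonium ion may be retarded by the neighbouring quaternary C10, so that the betaine is consumed by alkylation of the hydrazide or by elimination. The fallback sets out from 18 and comes back at 20, with a preformed alkyl halide and a thermal Williamson ether synthesis. Selective iodination of the primary hydroxyl (PPh3, I2, imidazole, CH2Cl2, 0 °C) should give the C11 iodide of 18 F7, which is heated with 19 and Cs2CO3 in DMF at 60 °C.

Further compounds
F1 | step 9 | (3E,7S)-7-({[tert-butyl(dimethyl)silyl]oxy}methyl)-5-hydroxy-2,2,8-trimethyl-6-methylidene-9-oxodec-3-enal (epimers at C-5 and C-8) | O=CC(C)(C)/C=C/C(O)C(=C)[C@@H](CO[Si](C)(C)C(C)(C)C)C(C)C(C)=O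
F2 | step 9 | (3E)-4-[4-({[tert-butyl(dimethyl)silyl]oxy}methyl)-5,6-dimethyl-3-methylidene-3,4-dihydro-2H-pyran-2-yl]-2,2-dimethylbut-3-enal (C-4 of the pyran as in 13, both C-2 epimers) | CC1=C(C)[C@H](CO[Si](C)(C)C(C)(C)C)C(=C)C(/C=C/C(C)(C)C=O)O1
F3 | step 10 | C3 tert-butyldimethylsilyl ether of 15 | C=C1C=C[C@@H]2C(C)(C)[C@H](O[Si](C)(C)C(C)(C)C)CC(=O)[C@@]2(C)[C@@H]1CO[Si](C)(C)C(C)(C)C
F4 | step 10 | C1 alcohol from F3 (either epimer) | C=C1C=C[C@@H]2C(C)(C)[C@H](O[Si](C)(C)C(C)(C)C)CC(O)[C@@]2(C)[C@@H]1CO[Si](C)(C)C(C)(C)C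
F5 | step 10 | S-methyl xanthate of F4 | C=C1C=C[C@@H]2C(C)(C)[C@H](O[Si](C)(C)C(C)(C)C)CC(OC(=S)SC)[C@@]2(C)[C@@H]1CO[Si](C)(C)C(C)(C)C
F6 | step 10 | bis(tert-butyldimethylsilyl) ether of 18 | C=C1C=C[C@@H]2C(C)(C)[C@H](O[Si](C)(C)C(C)(C)C)CC[C@@]2(C)[C@@H]1CO[Si](C)(C)C(C)(C)C
F7 | step 13 | C11 iodide of 18 | C=C1C=C[C@@H]2C(C)(C)[C@H](O)CC[C@@]2(C)[C@@H]1CI
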